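**Plan**

- Labels: in the half carrying the free phenol, C7 is the ArCH–O carbon, C8 the ring-fusion carbon and C9 the OCH2 carbon; C7', C8', C9' are the same positions of the prenyloxyaryl half. Ring A is C7–O–C9'–C8'–C8 (aryl endo), ring B is C7'–O–C9–C8–C8' (aryl exo).
- Cuts, in retrosynthetic order: the silyl and prenyl ethers; O–C9 of ring B (back to a diol, then to the C9 lactone); the hydrogens at C7 and C8 (back to a C7=C8 enol ether); O–C9' of ring A (back to a C7 ketone and a C8–C9' cyclopropane bond); C8–C8' and C8–C9' in one oxidative step; last the ester C9–O and C8–C9.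
- Enabling feature: C8 is flanked by C7 and C9, so with C7 as ketone and C9 as ester carbonyl the unit C7–C8–C9 is an aroylacetate. The C9–O–C7' linkage of ring B makes it the ester of a 1-arylallyl alcohol whose vinyl group is C8'=C9', so a radical at C8 heads a hex-5-enyl chain.
- Forward order: the two vanillin-type halves are joined as the beta-keto ester; the mediated anodic radical cyclisation closes ring B as a lactone together with the C8–C9'–C8' cyclopropane; a cyclopropyl ketone to dihydrofuran shift makes ring A; the C7=C8 bond is reduced; ring B is opened by hydride, the freed phenol prenylated, ring B reclosed as the ether and the silyl group removed.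
- Stereochemistry: C7' (S) comes from lipase resolution of the allylic alcohol; C8' follows from C7' in the 5-exo radical closure (trans); C7 and C8 come from proton and hydride delivery to the convex face of the bicyclic enol ether (cis fusion, endo aryl); the C7'–O bond is never broken afterwards.

Key step: step 7

Remark: read from the SMILES string the target is the 7R,8R,7'S,8'R isomer, with the hydroxyaryl group at C7 endo (trans to H8) and the prenyloxyaryl group at C7' exo; the route is planned for this isomer.

**Route**

Step 1
Reactants: 1 vanillin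
Product: 2 4-formyl-2-methoxyphenyl pivalate
Conditions: t-BuCOCl, Et3N, DMAP (cat.), CH2Cl2, 0 °C to rt
Reagents that add atoms: pivaloyl chloride, CC(C)(C)C(=O)Cl
Why: DMAP-catalysed acylation of the phenol gives a hindered aryl ester that should survive the Grignard addition and later deactivates this arene toward oxidation and acid.

Step 2
Reactants: 2 4-formyl-2-methoxyphenyl pivalate; 3 vinylmagnesium bromide
Product: 4 rac-1-(3-methoxy-4-pivaloyloxyphenyl)prop-2-en-1-ol
Conditions: CH2=CHMgBr (1.05 equiv), THF, −78 °C; then aq. NH4Cl
Reagents that add atoms: none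
Why: Grignard 1,2-addition to the aldehyde is much faster at −78 °C than attack on the hindered aryl pivalate, and the carbinol centre C7' is formed racemic at this stage.

Step 3
Reactants: 4 rac-1-(3-methoxy-4-pivaloyloxyphenyl)prop-2-en-1-ol
Product: 5 (S)-1-(3-methoxy-4-pivaloyloxyphenyl)prop-2-en-1-ol
Conditions: Novozym 435 (immobilised Candida antarctica lipase B), vinyl acetate, t-BuOMe, 30 °C, run slightly beyond half conversion; chromatography
Reagents that add atoms: none
Why: Lipase-catalysed kinetic resolution by transesterification, in which the enzyme's usual preference for secondary alcohols (aryl large, vinyl medium) acetylates the (R)-alcohol, so the (S)-alcohol should be left in high enantiomeric purity and fixes C7' of the target.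

Step 4
Reactants: 6 vanillic acid
Product: 8 3-methoxy-4-(triisopropylsilyloxy)benzoic acid, via bis-silylated vanillic acid 7 (not isolated)
Conditions: i-Pr3SiCl (2.3 equiv), imidazole, DMF, rt; then AcOH/THF/H2O, rt
Reagents that add atoms: triisopropylsilyl chloride, CC(C)[Si](Cl)(C(C)C)C(C)C
Why: Silylation of both acidic OH groups followed by selective hydrolysis of the far more labile silyl ester, the phenolic silyl ether being stable to aqueous AcOH.

Step 5
Reactants: 8 3-methoxy-4-(triisopropylsilyloxy)benzoic acid; 9 Meldrum's acid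
Product: 10 5-[hydroxy(3-methoxy-4-triisopropylsilyloxyphenyl)methylidene]-2,2-dimethyl-1,3-dioxane-4,6-dione
Conditions: DCC, DMAP, CH2Cl2, 0 °C to rt; cold aq. KHSO4 wash
Reagents that add atoms: none
Why: Carbodiimide-mediated C-acylation of Meldrum's acid with DMAP as acyl-transfer agent gives the enolised acyl Meldrum's acid, a stable acylketene precursor.

Step 6
Reactants: 10 acyl Meldrum's acid; 5 (S)-1-(3-methoxy-4-pivaloyloxyphenyl)prop-2-en-1-ol
Product: 12 (S)-1-(3-methoxy-4-pivaloyloxyphenyl)allyl 3-(3-methoxy-4-triisopropylsilyloxyphenyl)-3-oxopropanoate, via aroylketene 11 (not isolated)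
Conditions: toluene, 85 °C
Reagents that add atoms: none
Why: Thermolysis of the acyl Meldrum's acid releases acetone and CO2 and gives the aroylketene, which the secondary allylic alcohol traps under neutral conditions, so the ester C9–O bond forms without touching C7' or ionising the allylic benzylic position.

Step 7
Reactants: 12 (S)-1-(3-methoxy-4-pivaloyloxyphenyl)allyl 3-(3-methoxy-4-triisopropylsilyloxyphenyl)-3-oxopropanoate
Product: 13 (1R,4S,5S)-1-(3-methoxy-4-triisopropylsilyloxybenzoyl)-4-(3-methoxy-4-pivaloyloxyphenyl)-3-oxabicyclo[3.1.0]hexan-2-one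
Conditions: Mn(OAc)2·4H2O (20 mol%), Cu(OAc)2·H2O (1 equiv, regenerated in the cell), KOAc, AcOH, 50 °C, N2, divided cell, graphite-felt anode, Pt cathode, constant current, about 2.2 F/mol
Reagents that add atoms: none
Why: Proposed new method: the closest known reaction is the stoichiometric Mn(OAc)3/Cu(OAc)2 oxidative cyclisation of 1-arylallyl acetoacetates to 1-acetyl-4-aryl-3-oxabicyclo[3.1.0]hexan-2-ones; new here are the regeneration of trivalent manganese at the anode from catalytic Mn(OAc)2 (established for additions of beta-dicarbonyl compounds to alkenes but not for this cyclisation) and the aroyl group in place of acetyl. Trivalent manganese oxidises the enolised beta-keto ester to an electrophilic radical at C8, which adds to C8' in a 5-exo-trig closure that forms ring B as its lactone; divalent copper then captures the primary C9' radical as an alkylcopper species, and the still enolisable C8 attacks C9' with loss of monovalent copper in a 3-exo-tet closure of the cyclopropane, both metals being reoxidised in the anolyte. C8' is set by C7' through a chair-like 5-exo transition state with the aryl group pseudo-equatorial, which places the C8'–C9' bond trans to the aryl group, and the quaternary C8 is fixed relative to C8' because the three-membered ring can only be cis-fused to the lactone. The step needs the oxidant to act on the beta-keto ester alone and the C9' radical to be intercepted before it adds to the ortho position of the aroyl ring: the manganese couple is turned over well below the potentials of the two arenes, which are further deactivated by the ketone and by the pivalate, a full equivalent of Cu(OAc)2 makes capture of the primary radical fast, and the cell divider keeps copper away from the cathode.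

Step 8
Reactants: 13 (1R,4S,5S)-1-aroyl-4-aryl-3-oxabicyclo[3.1.0]hexan-2-one
Product: 14 (3S,3aR)-6-(3-methoxy-4-triisopropylsilyloxyphenyl)-3-(3-methoxy-4-pivaloyloxyphenyl)-3a,4-dihydro-1H,3H-furo[3,4-c]furan-1-one
Conditions: DABCO (30 mol%), dry DMSO, 110 °C
Reagents that add atoms: none
Why: Amine-catalysed Cloke–Wilson rearrangement, in which DABCO opens the doubly activated cyclopropane by SN2 attack at the unhindered C9' methylene and the aroyl lactone enolate then displaces the ammonium group through the ketone oxygen (5-exo-tet) to form O–C9' of ring A, leaving C7' and C8' untouched.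

Step 9
Reactants: 14 bicyclic enol ether lactone
Product: 15 (3S,3aR,6R,6aS)-6-(3-methoxy-4-triisopropylsilyloxyphenyl)-3-(3-methoxy-4-pivaloyloxyphenyl)tetrahydro-1H,3H-furo[3,4-c]furan-1-one
Conditions: Et3SiH, CF3CO2H, CH2Cl2, −20 to 0 °C
Reagents that add atoms: none
Why: Ionic hydrogenation of a push-pull enol ether (beta-alkoxy enoate), in which protonation at C8 gives the cis-fused aryl-stabilised oxocarbenium ion and Et3SiH delivers hydride to C7 from the convex face, anti to the C9 carbonyl, so that H7, H8 and H8' should be cis and the aryl group at C7 endo.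

Step 10
Reactants: 15 endo,exo-furofuranone
Product: 16 4-[(S)-hydroxy[(3R,4R,5R)-4-(hydroxymethyl)-5-(3-methoxy-4-triisopropylsilyloxyphenyl)oxolan-3-yl]methyl]-2-methoxyphenol
Conditions: LiAlH4, THF, 0 °C to rt; aq. potassium sodium tartrate work-up
Reagents that add atoms: none
Why: LiAlH4 reduces the lactone to the 1,4-diol by acyl C9–O cleavage and removes the aryl pivalate in the same operation, so only the phenol that is to be prenylated is freed while the aryl silyl ether and all stereocentres stay intact.

Step 11
Reactants: 16 phenol diol; 17 prenyl bromide (1-bromo-3-methylbut-2-ene)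
Product: 18 (S)-[(3R,4R,5R)-4-(hydroxymethyl)-5-(3-methoxy-4-triisopropylsilyloxyphenyl)oxolan-3-yl][3-methoxy-4-(3-methylbut-2-enyloxy)phenyl]methanol
Conditions: K2CO3, dry acetone, rt
Reagents that add atoms: none
Why: Williamson etherification, in which K2CO3 deprotonates only the phenol, so the allylic bromide should alkylate it by SN2 in the presence of the two alcohols.

Step 12
Reactants: 18 prenyl ether diol
Product: 20 (1R,3aR,4S,6aR)-1-(3-methoxy-4-triisopropylsilyloxyphenyl)-4-[3-methoxy-4-(3-methylbut-2-enyloxy)phenyl]tetrahydro-1H,3H-furo[3,4-c]furan, via primary methanesulfonate 19 (not isolated)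
Conditions: MeSO2Cl (1.1 equiv), pyridine, 0 °C to rt
Reagents that add atoms: none
Why: Selective sulfonylation of the primary alcohol followed by intramolecular Williamson-type 5-exo-tet displacement by the C7' hydroxyl closes ring B with the C7'–O bond intact, hence with retention at C7' (exo aryl, also the more stable arrangement).

Step 13
Reactants: 20 O-triisopropylsilyl furofuran
Product: 21 4-[(1R,3aR,4S,6aR)-4-[3-methoxy-4-(3-methylbut-2-enyloxy)phenyl]tetrahydro-1H,3H-furo[3,4-c]furan-1-yl]-2-methoxyphenol (target)
Conditions: Bu4NF, AcOH, THF, 0 °C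
Reagents that add atoms: none
Why: Fluoride-mediated cleavage of the aryl silyl ether, buffered with AcOH so that no free phenoxide can open the endo benzylic ether at C7 through a quinone methide, with the prenyl ether inert.

**Compound list**

1 | vanillin | COc1cc(C=O)ccc1O | starting material
2 | 4-formyl-2-methoxyphenyl pivalate | COc1cc(C=O)ccc1OC(=O)C(C)(C)C | intermediate
3 | vinylmagnesium bromide | C=C[Mg]Br | starting material
4 | rac-1-(3-methoxy-4-pivaloyloxyphenyl)prop-2-en-1-ol | C=CC(O)c1ccc(OC(=O)C(C)(C)C)c(OC)c1 | intermediate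
5 | (S)-1-(3-methoxy-4-pivaloyloxyphenyl)prop-2-en-1-ol | O[C@@H](C=C)c1ccc(OC(=O)C(C)(C)C)c(OC)c1 | intermediate
6 | vanillic acid | COc1cc(C(=O)O)ccc1O | starting material
7 | triisopropylsilyl 3-methoxy-4-(triisopropylsilyloxy)benzoate (formed and consumed in step 4) | COc1cc(C(=O)O[Si](C(C)C)(C(C)C)C(C)C)ccc1O[Si](C(C)C)(C(C)C)C(C)C | intermediate
8 | 3-methoxy-4-(triisopropylsilyloxy)benzoic acid | COc1cc(C(=O)O)ccc1O[Si](C(C)C)(C(C)C)C(C)C | intermediate
9 | Meldrum's acid | CC1(C)OC(=O)CC(=O)O1 | starting material
10 | 5-[hydroxy(3-methoxy-4-triisopropylsilyloxyphenyl)methylidene]-2,2-dimethyl-1,3-dioxane-4,6-dione | COc1cc(C(O)=C2C(=O)OC(C)(C)OC2=O)ccc1O[Si](C(C)C)(C(C)C)C(C)C | intermediate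
11 | (3-methoxy-4-triisopropylsilyloxybenzoyl)ketene (formed and consumed in step 6) | COc1cc(C(=O)C=C=O)ccc1O[Si](C(C)C)(C(C)C)C(C)C | intermediate
12 | (S)-1-(3-methoxy-4-pivaloyloxyphenyl)allyl 3-(3-methoxy-4-triisopropylsilyloxyphenyl)-3-oxopropanoate | COc1cc(C(=O)CC(=O)O[C@@H](C=C)c2ccc(OC(=O)C(C)(C)C)c(OC)c2)ccc1O[Si](C(C)C)(C(C)C)C(C)C | intermediate
13 | (1R,4S,5S)-1-(3-methoxy-4-triisopropylsilyloxybenzoyl)-4-(3-methoxy-4-pivaloyloxyphenyl)-3-oxabicyclo[3.1.0]hexan-2-one (aryl at C4 trans to the cyclopropane CH2) | COc1cc(C(=O)[C@@]23C[C@@H]2[C@@H](c2ccc(OC(=O)C(C)(C)C)c(OC)c2)OC3=O)ccc1O[Si](C(C)C)(C(C)C)C(C)C | intermediate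
14 | (3S,3aR)-6-(3-methoxy-4-triisopropylsilyloxyphenyl)-3-(3-methoxy-4-pivaloyloxyphenyl)-3a,4-dihydro-1H,3H-furo[3,4-c]furan-1-one | COc1cc(C2=C3C(=O)O[C@H](c4ccc(OC(=O)C(C)(C)C)c(OC)c4)[C@H]3CO2)ccc1O[Si](C(C)C)(C(C)C)C(C)C | intermediate
15 | (3S,3aR,6R,6aS)-6-(3-methoxy-4-triisopropylsilyloxyphenyl)-3-(3-methoxy-4-pivaloyloxyphenyl)tetrahydro-1H,3H-furo[3,4-c]furan-1-one | COc1cc([C@@H]2OC[C@H]3[C@@H]2C(=O)O[C@@H]3c2ccc(OC(=O)C(C)(C)C)c(OC)c2)ccc1O[Si](C(C)C)(C(C)C)C(C)C | intermediate
16 | 4-[(S)-hydroxy[(3R,4R,5R)-4-(hydroxymethyl)-5-(3-methoxy-4-triisopropylsilyloxyphenyl)oxolan-3-yl]methyl]-2-methoxyphenol | COc1cc([C@@H]2OC[C@H]([C@H](O)c3ccc(O)c(OC)c3)[C@@H]2CO)ccc1O[Si](C(C)C)(C(C)C)C(C)C | intermediate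
17 | prenyl bromide (1-bromo-3-methylbut-2-ene) | CC(C)=CCBr | starting material
18 | (S)-[(3R,4R,5R)-4-(hydroxymethyl)-5-(3-methoxy-4-triisopropylsilyloxyphenyl)oxolan-3-yl][3-methoxy-4-(3-methylbut-2-enyloxy)phenyl]methanol | COc1cc([C@@H]2OC[C@H]([C@H](O)c3ccc(OCC=C(C)C)c(OC)c3)[C@@H]2CO)ccc1O[Si](C(C)C)(C(C)C)C(C)C | intermediate
19 | primary methanesulfonate of 18 (formed and consumed in step 12) | COc1cc([C@@H]2OC[C@H]([C@H](O)c3ccc(OCC=C(C)C)c(OC)c3)[C@@H]2COS(C)(=O)=O)ccc1O[Si](C(C)C)(C(C)C)C(C)C | intermediate
20 | (1R,3aR,4S,6aR)-1-(3-methoxy-4-triisopropylsilyloxyphenyl)-4-[3-methoxy-4-(3-methylbut-2-enyloxy)phenyl]tetrahydro-1H,3H-furo[3,4-c]furan | COc1cc([C@@H]2OC[C@H]3[C@@H]2CO[C@@H]3c2ccc(OCC=C(C)C)c(OC)c2)ccc1O[Si](C(C)C)(C(C)C)C(C)C | intermediate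
21 | 4-[(1R,3aR,4S,6aR)-4-[3-methoxy-4-(3-methylbut-2-enyloxy)phenyl]tetrahydro-1H,3H-furo[3,4-c]furan-1-yl]-2-methoxyphenol | COc1cc([C@@H]2OC[C@H]3[C@@H]2CO[C@@H]3c2ccc(OCC=C(C)C)c(OC)c2)ccc1O | target

**Step count and risks**

Total steps: 13. Longest linear sequence: 11 steps (steps 1–3, then 6–13); the branch from vanillic acid (steps 4 and 5) joins at step 6.

Steps most likely to fail:

1. Step 7 (key step). The manganese mediator may not turn over cleanly, so that the enol or an arene is oxidised directly at the anode. The primary C9' radical may add to the ortho position of the aroyl ring before copper captures it. Acetate may also desilylate the aryl ether, after which the phenol would be oxidised. The fallback replaces the radical by a carbenoid, sets out from 12 and returns at 13. Diazo transfer (Regitz) with 4-acetamidobenzenesulfonyl azide and Et3N in MeCN should give (S)-1-(3-methoxy-4-pivaloyloxyphenyl)allyl 2-diazo-3-(3-methoxy-4-triisopropylsilyloxyphenyl)-3-oxopropanoate F1. Rh2(OAc)4 (1 mol%) in CH2Cl2 at reflux should then form the rhodium carbenoid, which cyclopropanates the tethered vinyl group intramolecularly to give 13. The cyclopropane is again necessarily cis-fused; the isomer with the aryl group trans to the cyclopropane methylene is expected to predominate and any cis isomer would be removed by chromatography.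

2. Step 8. At the temperature needed for the amine to open the bicyclic cyclopropane, ring opening may be too slow, or the zwitterion may decompose, or the aryl ester may be transacylated. The fallback is a stepwise polar route from 13 back to 14. MgI2 in THF at rt should open the cyclopropane by homo-conjugate attack of iodide at C9' and give, after aqueous quench, (4S,5S)-4-(iodomethyl)-3-(3-methoxy-4-triisopropylsilyloxybenzoyl)-5-(3-methoxy-4-pivaloyloxyphenyl)oxolan-2-one F2 (epimeric or enolised at C3). Ag2CO3 in toluene at 60 °C in the dark should then assist ionisation of the iodide and steer the enol to O-alkylation, closing the dihydrofuran ring of 14.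

3. Step 9. Under acid the electron-rich benzylic C7–O bond of the product may ionise, leading to reductive ring opening or to epimerisation toward the more stable exo aryl group, and the silyl ether may be lost. The fallback goes from 14 to 15 by heterogeneous hydrogenation (H2, 1–4 bar, Pd/C, EtOAc, rt), a neutral syn addition to the tetrasubstituted enol ether from the convex face that should give the same all-cis arrangement. It would be stopped after uptake of one equivalent of H2 to spare the benzylic C–O bonds. No new compound arises (F0).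

**Further compounds**

F1 | step 7 | (S)-1-(3-methoxy-4-pivaloyloxyphenyl)allyl 2-diazo-3-(3-methoxy-4-triisopropylsilyloxyphenyl)-3-oxopropanoate | COc1cc(C(=O)C(=[N+]=[N-])C(=O)O[C@@H](C=C)c2ccc(OC(=O)C(C)(C)C)c(OC)c2)ccc1O[Si](C(C)C)(C(C)C)C(C)C
F2 | step 8 | (4S,5S)-4-(iodomethyl)-3-(3-methoxy-4-triisopropylsilyloxybenzoyl)-5-(3-methoxy-4-pivaloyloxyphenyl)oxolan-2-one | COc1cc(C(=O)C2C(=O)O[C@H](c3ccc(OC(=O)C(C)(C)C)c(OC)c3)[C@H]2CI)ccc1O[Si](C(C)C)(C(C)C)C(C)C
F0 | step 9 | none | none
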